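A small charge of single-handed free catalyst, 1.1 mol%, works here on a racemate, and the east run's last reading shows more left-handed product than right-handed product.

| setting | west | south-east | east | Thursday's | Friday's |
|---|---|---|---|---|---|
| left-handed substrate | 0.028 M | 0.028 M | 0.028 M | 0.028 M | 0.028 M |
| right-handed substrate | 0.028 M | 0.028 M | 0.028 M | 0.028 M | 0.028 M |
| partner | 1.1 equiv | 1.6 equiv | 3.3 equiv | 1.00 equiv | 3.00 equiv |
| free catalyst | 1.1 mol% | 1.1 mol% | 1.1 mol% | 1.1 mol% | 1.1 mol% |
| added ligand | 0.67 mM | 0.67 mM | 0.67 mM | 0.67 mM | 0.67 mM |
| remark | run made earlier | run made earlier | run made earlier |  |  |
| time |  |  |  | 30 min | 30 min |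

- west (time / min: left-handed product / %, right-handed product / %): 1.33: 2.2, 0.8; 2.50: 4.2, 1.8; 4.00: 5.6, 2.5; 8.00: 9.6, 4.2; 15.0: 14.3, 6.6
- south-east (time / min: left-handed product / %, right-handed product / %): 1.33: 3.0, 0.7; 4.00: 8.1, 3.5; 8.00: 13.7, 6.1; 10.0: 15.3, 7.0; 15.0: 18.8, 8.8
- east (time / min: left-handed product / %, right-handed product / %): 1.33: 6.5, 2.9; 4.00: 15.9, 7.4; 8.00: 24.2, 11.7; 10.0: 27.4, 13.2; 15.0: 32.0, 17.2

(standard deviation of a reading: 0.3 percentage points)

- free catalyst is single-handed; left-handed substrate and right-handed substrate are mirror images of each other, charged as a racemate, each of them at the stated concentration
- the numbers in the tables scatter by 0.3 percentage points (one standard deviation)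
- on the list of suspects stand: partner + free catalyst + left-handed substrate -> free catalyst + left-handed product; free catalyst + added ligand <-> idle complex; partner + free catalyst -> spent catalyst; partner -> decomposed reagent; partner + free catalyst + right-handed substrate -> free catalyst + right-handed product
- an excess is below zero if the other one leads

* the flask that ends with the higher excess of left-handed product over right-handed product in the product, or "neither" when 2 percentage points or less lies between them (Thursday's / Friday's / neither)
* excess of left-handed product over right-handed product in the product at the end, Thursday's
* excess of left-handed product over right-handed product in the product at the end, Friday's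

On the list of suspects, each substrate is consumed at a rate equal to its rate constant times c(partner), c(free catalyst) and its own concentration. The two rate laws share c(partner) and c(free catalyst), so these cancel when I divide one by the other. Integrating what remains gives a constant, the selectivity factor s.

Each substrate was charged as half of the total, and the east run's last reading shows more left-handed product than the last reading of either other run, so I read s from it: s = 2.42. The west run's last reading gives 2.38. I carry s, the logarithm of the fraction of left-handed substrate left divided by that of the fraction of right-handed substrate left.

The rule follows from it. If a fraction a of left-handed substrate is left, then a^(1/s) of right-handed substrate is left, and the excess is the difference of the two losses over their sum. Near the start this gives (s−1)/(s+1), or 41.6 %, and it falls as the flask proceeds. The east run's last reading stands at 30.1 %, the west run's at 36.8 %.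

Thursday's flask has less partner than the west run, so despite twice the west run's time I expect it near the west value. Friday's flask is close to the east charge and has twice the time, so I expect it below the east value. I therefore choose Thursday's.

The forecast reasons that “the product excess depends essentially only on conversion”. It names Thursday's, with 36.3 % for Thursday's flask and 26.5 % for Friday's.

The simulation gives Thursday's, with 38.2 % for Thursday's flask and 28.2 % for Friday's.

    partner + free catalyst + left-handed substrate → free catalyst + left-handed product (k = 88.0 M⁻² s⁻¹)
    free catalyst + added ligand ⇌ idle complex, settled at all times (K = 650 M⁻¹)
    partner + free catalyst → spent catalyst (k = 6.60 × 10⁻⁴ M⁻¹ s⁻¹)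
    partner → decomposed reagent (k = 5.10 × 10⁻⁴ s⁻¹)
    partner + free catalyst + right-handed substrate → free catalyst + right-handed product (k = 35.0 M⁻² s⁻¹)

Thursday's flask keeps 66 % of its left-handed substrate. With s, the rule then leaves 84.2 % of the right-handed substrate, against 85 % in the flask, and gives an excess of 36.6 %. The neighbouring flask is Thursday's with 4.4 mol% of free catalyst, and it keeps 45 % of its left-handed substrate. There the rule leaves 71.9 % of the right-handed substrate, against 73 %, and gives 32.4 %, while that flask ends at 33.8 %.

The data stem from a simulated flask for substances that don't exist; noise was put on by code.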